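If a steady feed of 8.0 h delivers its mean portion after 4.00 h, half the feed time, I can replace the rising curve by its mean and call that time the lag. The lag leaves alpha 8.00 h against 12 h for epsilon. I call this count full-charge hours, the time at 70 °C with the whole charge taken as present.

| flask | substrate | reagent | temperature | remark | time |
|---|---|---|---|---|---|
| dawn | 0.063 M | 0.158 M | 65 °C | run made earlier |  |
| dusk | 0.063 M | 0.079 M | 76 °C | run made earlier |  |
| noon | 0.063 M | 0.32 M | 65 °C | run made earlier |  |
| alpha | 0.063 M | 0.158 M (fed, over 8.0 h) | 70 °C | all else is in the flask from the start; the feed brings no volume worth counting | 12 h |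
| theta | 0.063 M | 0.158 M (fed, over 8.0 h) |  | the addition at 50 °C, then warmed to 70 °C; the feed brings no volume worth counting | 12 h |
| epsilon | 0.063 M | 0.158 M | 70 °C | everything together at the start | 12 h |
| gamma | 0.063 M (fed, over 8.0 h) | 0.158 M | 70 °C | all else is in the flask from the start; the feed brings no volume worth counting | 12 h |

- dawn (time / h: target / %, substrate / %): 1.00: 8.1, 92.6; 2.00: 12.2, 85.4; 5.00: 24.6, 72.4; 12.0: 37.9, 49.6
- dusk (time / h: target / %, substrate / %): 2.00: 14.5, 82.4; 5.00: 20.7, 70.1; 10.0: 26.2, 53.6; 15.0: 26.2, 44.2
- noon (time / h: target / %, substrate / %): 4.00: 35.5, 59.8; 8.00: 48.7, 41.5; 10.0: 52.2, 35.3; 15.0: 52.8, 25.0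

(readings scatter by 1 percentage point)

* the flask with the highest amount of target, in percent of the substrate charged ("all alike" if they lie within 1.5 percentage points) (alpha / theta / epsilon / gamma / all alike)
* final target, as a percentage of the substrate charged, in alpha
* final target, as a percentage of the substrate charged, in theta
* final target, as a percentage of the substrate charged, in epsilon
* final target, as a percentage of the substrate charged, in gamma

- the numbers in the tables scatter with a standard deviation of 1 percentage point

The lag is the first rung of my ladder. Next comes the substrate's pseudo-first-order lifetime. The dawn run reads 15.5 h, and the noon run, with 2.03 times the reagent, reads 7.78 h, a lifetime shorter by a factor of 1.99 in these two readings. The dusk run, scaled to the dawn charge, reads 5.17 h, and the geometric mean gives roughly 8.94 h at 70 °C.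

The top rung is the target's lifetime. On the late stretches of noon and dusk the target reads flat while substrate falls, so I take its loss there as matching its making. Noon reads 25.5 h, dusk reads 13.9 h, and their geometric mean is 18.8 h. The lag is shorter than the substrate lifetime, and 12 h is shorter than the target lifetime, so I rank the flasks by their hours.

Gamma also gets 8.00 h. Carrying the dawn and dusk lifetimes down to 50 °C, I reckon theta's chemistry during the feed 7.36 times slower, which gives theta 4.54 h. My ranking is epsilon, then alpha tied with gamma, then theta. The mean carries an error: the dawn run's last reading gives a lifetime of 17.1 h against 15.5 h before it, so in that run late hours count for less.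

The forecast gives epsilon 40.5 %, alpha 37.5 %, gamma 34 % and theta 28.5 %, holding for alpha that “the slow feed delays formation more than it saves reagent”. It separates the two flasks I tie.

The flasks give epsilon 38.7 %, alpha 36.4 %, gamma 30.7 % and theta 29.8 %, so epsilon stands highest.

    substrate + reagent → target + by-product (k = 0.730 M⁻¹ h⁻¹, Ea = 80.0 kJ mol⁻¹)
    target ⇌ isomer of the product (K = 1.10, k = 0.0770 h⁻¹, Ea = 117 kJ mol⁻¹, ΔH = 9.00 kJ mol⁻¹)
    substrate + target → side product (k = 0.0540 M⁻¹ h⁻¹, Ea = 83.0 kJ mol⁻¹)
    2 reagent → self-condensation product (k = 0.200 M⁻¹ h⁻¹, Ea = 79.0 kJ mol⁻¹)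
    (constants at 70 °C)

Alpha and gamma share 8.00 h but differ by 5.7 points, and at the end gamma keeps 45.4 % of its reagent charge against 57.7 % in alpha. Theta's 4.54 h and its remaining substrate, 64 %, give a lifetime of 10.2 h. Gamma dosed over 0.800 h has 11.6 h and ends at 38.1 % target.

(The data are simulated with made-up constants.)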